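**Assumption:** the target has no stereocentre (the pyran C=C is endocyclic), so it is achiral and needs no enantiocontrol; it is drawn throughout as the enol tautomer of the given SMILES.

## Retrosynthetic overview

1. Target 10 ⇒ 2H-pyran annulation with prenal (C–C, then C–O by oxa-6π) on the only free aromatic C–H of mixed dimer 7.
2. Dimer 7 ⇒ symmetric bis(propionylphloroglucinyl)methane 5 by removing two C-methyls from one ring; forward, a double C-methylation dearomatizes one ring and breaks the symmetry.
3. Dimer 5 ⇒ two molecules of propionylphloroglucinol 3 plus formaldehyde; 3 ⇒ phloroglucinol 1 plus propionyl chloride 2.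
4. Ring order: both carbocycles come from phloroglucinol; the cyclohexadienone is made by dearomatization (step 3) and the pyran is closed last (step 4).

## Route

Step 1
Reactants: 1 phloroglucinol (benzene-1,3,5-triol, anhydrous); 2 propionyl chloride
Product: 3 1-(2,4,6-trihydroxyphenyl)propan-1-one (propionylphloroglucinol)
Conditions: AlCl3 (3.5 equiv), PhNO2–CH2Cl2, 0 °C → 45 °C, 12 h; ice/1 M HCl
Reagents that add atoms: none
Why: Friedel–Crafts C-acylation of a very electron-rich arene, where the AlCl3-chelated aryl ketone product is deactivated so the reaction stops at mono-acylation; no stereocentre is formed.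

Step 2
Reactants: 3 1-(2,4,6-trihydroxyphenyl)propan-1-one (2.0 equiv)
Product: 5 bis(2,4,6-trihydroxy-3-propanoylphenyl)methane, via hydroxymethyl adduct 4 (not isolated)
Conditions: 37% aq. CH2O (0.95 equiv per two 3), NaOH (1 equiv per 3), H2O, 0 °C → rt, 30 min; then 1 M HCl, filter, recrystallize
Reagents that add atoms: formaldehyde, C=O
Why: base-mediated hydroxymethylation to 4, loss of water to an o-quinone methide and Michael addition of a second phloroglucinolate give the methylene-bridged homodimer (classical methylene-bis-phloroglucinol condensation), with a slight deficit of formaldehyde keeping trimers low; the product is achiral.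

Step 3
Reactants: 5 bis(2,4,6-trihydroxy-3-propanoylphenyl)methane
Product: 7 3,5-dihydroxy-4,4-dimethyl-2-propanoyl-6-[(2,4,6-trihydroxy-3-propanoylphenyl)methyl]cyclohexa-2,5-dien-1-one, via mono-C-methyl dimer 6 (not isolated)
Conditions: NaOMe (4.0 equiv), MeI (2.0 equiv, added over 2 h), MeOH, 0 °C → rt, 8 h, N2; 1 M HCl; chromatography (recover 5)
Reagents that add atoms: iodomethane, CI
Why: Proposed new method: the polyphenolate of 5 is C-methylated at the single free C–H of one ring to give 6, whose newly alkylated carbon should then be the most nucleophilic carbon in the molecule (alkylated phloroglucinolate carbons react faster than C–H ones, which is why gem-dialkylation dominates in filicinic acid, syncarpic acid and lupulone syntheses), so the second MeI goes to the same carbon and that ring alone becomes a vinylogous-acid enolate that is a poor C-nucleophile and resists further methylation, while the bridge-bearing carbons are shielded by the diarylmethane arm and the untouched ring competes only statistically; the closest known reaction is the NaOMe/MeI dearomative gem-dimethylation of monomeric acylphloroglucinols to acylfilicinic acids; the new quaternary carbon carries two identical methyls, so no stereocentre is created.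

Step 4
Reactants: 7 3,5-dihydroxy-4,4-dimethyl-2-propanoyl-6-[(2,4,6-trihydroxy-3-propanoylphenyl)methyl]cyclohexa-2,5-dien-1-one; 8 3-methylbut-2-enal (prenal, 1.5 equiv)
Product: 10 target 6-[(5,7-dihydroxy-2,2-dimethyl-8-propanoyl-2H-chromen-6-yl)methyl]-3,5-dihydroxy-4,4-dimethyl-2-propanoylcyclohexa-2,5-dien-1-one, via Z-oxatriene 9 (not isolated)
Conditions: ethylenediammonium diacetate (EDDA, 20 mol%), THF–PhMe (1:4), 70 °C, 4–6 h
Reagents that add atoms: none
Why: amine-catalysed Knoevenagel-type condensation of prenal at the only remaining aromatic C–H gives the vinylogous o-quinone methide 9, which closes by oxa-6π electrocyclization (formal [3+3] chromene annulation) onto the oxygen next to the propionyl-bearing carbon, the other ortho OH being flanked by the bridge and hydrogen-bonded to the filicinic carbonyl; this regiochemistry is an expectation, not a certainty; the filicinic ring has no C–H nucleophile left and no stereocentre arises.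

## Compound list

1 | phloroglucinol (benzene-1,3,5-triol) | Oc1cc(O)cc(O)c1 | starting material
2 | propionyl chloride | CCC(=O)Cl | starting material
3 | 1-(2,4,6-trihydroxyphenyl)propan-1-one | CCC(=O)c1c(O)cc(O)cc1O | intermediate
4 | 1-[2,4,6-trihydroxy-3-(hydroxymethyl)phenyl]propan-1-one (not isolated) | CCC(=O)c1c(O)cc(O)c(CO)c1O | intermediate
5 | bis(2,4,6-trihydroxy-3-propanoylphenyl)methane (symmetric dimer) | CCC(=O)c1c(O)cc(O)c(Cc2c(O)cc(O)c(C(=O)CC)c2O)c1O | intermediate
6 | 1-[2,4,6-trihydroxy-3-methyl-5-[(2,4,6-trihydroxy-3-propanoylphenyl)methyl]phenyl]propan-1-one (not isolated) | CCC(=O)c1c(O)c(C)c(O)c(Cc2c(O)cc(O)c(C(=O)CC)c2O)c1O | intermediate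
7 | 3,5-dihydroxy-4,4-dimethyl-2-propanoyl-6-[(2,4,6-trihydroxy-3-propanoylphenyl)methyl]cyclohexa-2,5-dien-1-one | CCC(=O)C1=C(O)C(C)(C)C(O)=C(Cc2c(O)cc(O)c(C(=O)CC)c2O)C1=O | intermediate
8 | 3-methylbut-2-enal (prenal) | CC(C)=CC=O | starting material
9 | Z-oxatriene (not isolated): the former aromatic ring of 7 as a cyclohexadienone with exocyclic =CH–CH=CMe2 at the former C–H carbon, syn to the ring C=O that lies next to the propionyl-bearing carbon | CCC(=O)C1=C(O)C(C)(C)C(O)=C(CC2=C(O)/C(=C/C=C(C)C)C(=O)C(C(=O)CC)=C2O)C1=O | intermediate
10 | 6-[(5,7-dihydroxy-2,2-dimethyl-8-propanoyl-2H-chromen-6-yl)methyl]-3,5-dihydroxy-4,4-dimethyl-2-propanoylcyclohexa-2,5-dien-1-one | CCC(=O)C1=C(O)C(C)(C)C(O)=C(Cc2c(O)c3c(c(C(=O)CC)c2O)OC(C)(C)C=C3)C1=O | target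

## Step count and risks

Total step count: 4. Longest linear sequence: 4 (from phloroglucinol). Compound 3 is also sold, and buying it would leave three steps.

**Most likely to fail, in order:**

**Step 3 (desymmetrizing dearomatization).** Possible failures are a near-statistical mixture of 5, 7 and the bis-dearomatized dimer, competing methylation at a bridge-bearing carbon, or base-induced exchange of the methylene bridge. The fallback sets out from 3 and moves the dearomatization to the monomer. NaOMe/MeI in MeOH converts 3 into 3,5-dihydroxy-4,4-dimethyl-2-propanoylcyclohexa-2,5-dien-1-one (2-propionylfilicinic acid) F1. Then F1, 3 and aqueous formaldehyde in dilute NaOH give the cross-condensed dimer, and the two homodimers are removed by chromatography. The fallback comes back to the route at 7.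

**Step 4 (chromene annulation).** The ring may close onto the other ortho oxygen, giving the 6-propionyl/8-methylene isomer, or heat may scramble the bridge. The fallback sets out from 3 and fixes the regiochemistry on the monomer. Compounds 3 and 8 with EDDA give 1-(5,7-dihydroxy-2,2-dimethyl-2H-chromen-8-yl)propan-1-one F2, which is separated from its 6-propionyl isomer and confirmed by HMBC/NOE. F2 has a single free ring C–H (C-6). It is condensed with formaldehyde and 2-propionylfilicinic acid F1, made from 3 as in the fallback to step 3, in dilute aqueous base. The fallback comes back to the route at 10.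

**Step 2 (dimerization).** Because 3 has two equivalent free positions, over-condensation to trimers and oligomers is possible. The fallback sets out from 3 and delivers one methylene per molecule. A Mannich reaction of 3 (CH2O, Me2NH, EtOH, 0 °C) gives 1-[3-[(dimethylamino)methyl]-2,4,6-trihydroxyphenyl]propan-1-one F3. Heating F3 with 1.5 equiv of 3 in dioxane at 90 °C releases the o-quinone methide slowly, and 3 traps it. The fallback comes back to the route at 5.

## Further compounds

F1 | step 3 | 3,5-dihydroxy-4,4-dimethyl-2-propanoylcyclohexa-2,5-dien-1-one (2-propionylfilicinic acid) | CCC(=O)C1=C(O)C(C)(C)C(O)=CC1=O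
F2 | step 4 | 1-(5,7-dihydroxy-2,2-dimethyl-2H-chromen-8-yl)propan-1-one | CCC(=O)c1c(O)cc(O)c2c1OC(C)(C)C=C2
F3 | step 2 | 1-[3-[(dimethylamino)methyl]-2,4,6-trihydroxyphenyl]propan-1-one | CCC(=O)c1c(O)cc(O)c(CN(C)C)c1O
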